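**Retrosynthetic overview**
1. The C4'–Cl/C5'–Br pair comes last, by anti bromochlorination of a C4'=C5' alkene. C2–Br comes from C2–OH with inversion, C4–OH from an intramolecular oxa-Michael addition to a C2 enone, and the C1 gem-dimethyl group from enolate methylation.
2. Key disconnection is the ring-to-ring bond C5–C1'. The β-carbon of the latent cyclopentanone, as a titanated O-allyl carbamate (Hoppe homoenolate), adds to a carbonyl of cyclohexane-1,4-dione. The quaternary centre arises by 1,3-chirality transfer from a CBS-derived allylic alcohol.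
3. The sense of the cyclohexene (C4'=C5' rather than C4'=C3', which defines C1') is set by chiral lithium amide enolisation of the remaining ketone, then triflate-to-methyl coupling.
4. No ring is built: 2,3-dimethylcyclopent-2-enone and cyclohexane-1,4-dione are bought and joined in step 3.

Atom labels: cyclopentane C1 (CMe2), C2 (CHBr), C3 (CH2), C4 (CHOH), C5 (CMe); cyclohexane C1' (COH), C2', C3', C4' (CMeCl), C5' (CHBr), C6'. Target: (1R,2S,4S)-4-bromo-2-[(1R,3S,4S)-3-bromo-4-chloro-1-hydroxy-4-methylcyclohexyl]-2,3,3-trimethylcyclopentan-1-ol.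

Assumption: α-lithiation of the allyl carbamate goes with retention and lithium–titanium exchange with inversion (as for Hoppe's secondary 2-alkenyl carbamates), and the (R,R)-amide base enolises with the same sense as reported for 4-tert-butylcyclohexanone.

Step 1
Reactants: 1 2,3-dimethylcyclopent-2-en-1-one
Product: 2 (S)-2,3-dimethylcyclopent-2-en-1-ol
Conditions: (R)-2-methyl-CBS-oxazaborolidine ((R)-1-methyl-3,3-diphenyltetrahydro-1H,3H-pyrrolo[1,2-c][1,3,2]oxazaborole, 10 mol %), BH3·SMe2, THF, −20 °C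
Reagents that add atoms: none
Why: Corey–Bakshi–Shibata reduction in which the methyl-bearing alkenyl carbon acts as the large group, so the (R)-catalyst gives the (S)-allylic alcohol, the stereocentre that is later relayed to the quaternary carbon.

Step 2
Reactants: 2 (S)-2,3-dimethylcyclopent-2-en-1-ol
Product: 3 (S)-2,3-dimethylcyclopent-2-en-1-yl N,N-diisopropylcarbamate
Conditions: NaH, iPr2NCOCl, THF, reflux
Reagents that add atoms: N,N-diisopropylcarbamoyl chloride, CC(C)N(C(C)C)C(Cl)=O
Why: Acylation of the sodium alkoxide gives the Hoppe carbamate, the directing and stabilising group for α-lithiation, without touching the stereocentre.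

Step 3
Reactants: 3 (S)-2,3-dimethylcyclopent-2-en-1-yl N,N-diisopropylcarbamate; 4 cyclohexane-1,4-dione
Product: 7 (3R)-3-(1-hydroxy-4-oxocyclohexyl)-2,3-dimethylcyclopent-1-en-1-yl N,N-diisopropylcarbamate, via α-lithio carbamate 5 (not isolated), via triisopropoxytitanium reagent 6 (not isolated)
Conditions: s-BuLi, TMEDA, Et2O, −78 °C; ClTi(OiPr)3, −78 °C; 4 (3 equiv), THF, −78 → −30 °C
Reagents that add atoms: none
Why: Hoppe homoaldol reaction in which carbamate-directed α-lithiation (retention) and Li→Ti exchange (inversion) give a configurationally stable titanated 1-oxyallyl anion, a homoenolate equivalent whose γ-carbon (C5, the β-carbon of the latent cyclopentanone) adds to one carbonyl of 4 through a six-membered syn-SE' transition state on the titanium-bearing face, so the C–O stereocentre of 3 is relayed by 1,3-chirality transfer into the quaternary centre (R at this stage), while the weakly basic titanium reagent and excess 4 suppress enolisation and double addition.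

Step 4
Reactants: 7 (3R)-3-(1-hydroxy-4-oxocyclohexyl)-2,3-dimethylcyclopent-1-en-1-yl N,N-diisopropylcarbamate
Product: 9 (4R)-4-[(1R)-3-(diisopropylcarbamoyloxy)-1,2-dimethylcyclopent-2-en-1-yl]-4-hydroxycyclohex-1-en-1-yl trifluoromethanesulfonate, via dilithio enolate 8 (not isolated)
Conditions: lithium (R,R)-bis(1-phenylethyl)amide (2.3 equiv, from the amine and n-BuLi), LiCl, THF, −78 °C; PhNTf2, −78 → 0 °C
Reagents that add atoms: N-phenylbis(trifluoromethanesulfonimide), O=S(=O)(N(c1ccccc1)S(=O)(=O)C(F)(F)F)C(F)(F)F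
Why: Simpkins-type enantiotopic-group-selective deprotonation in which the large cyclopentenyl group locks the chair (alkoxide axial) and the C2-symmetric amide removes one of the two axial α-hydrogens with the sense known for 4-tert-butylcyclohexanone ((R,R)-base gives the (S)-type enolate), which distinguishes C5' from C3' and so makes C1' a defined (R) stereocentre, the enolate oxygen alone being triflated.

Step 5
Reactants: 9 (4R)-4-[(1R)-3-(diisopropylcarbamoyloxy)-1,2-dimethylcyclopent-2-en-1-yl]-4-hydroxycyclohex-1-en-1-yl trifluoromethanesulfonate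
Product: 10 (3R)-3-[(1R)-1-hydroxy-4-methylcyclohex-3-en-1-yl]-2,3-dimethylcyclopent-1-en-1-yl N,N-diisopropylcarbamate
Conditions: (MeBO)3, Pd(dppf)Cl2 (5 mol %), K2CO3, dioxane/H2O, 80 °C
Reagents that add atoms: trimethylboroxine, CB1OB(C)OB(C)O1
Why: Suzuki–Miyaura coupling of the enol triflate installs the C4' methyl group on the fixed double bond, the enol carbamate and tertiary alcohol being inert and no stereocentre being touched.

Step 6
Reactants: 10 (3R)-3-[(1R)-1-hydroxy-4-methylcyclohex-3-en-1-yl]-2,3-dimethylcyclopent-1-en-1-yl N,N-diisopropylcarbamate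
Product: 12 (3R)-3-[(1R)-1-hydroxy-4-methylcyclohex-3-en-1-yl]-2,2,3-trimethylcyclopentan-1-one, via lithium enolate 11 (not isolated)
Conditions: MeLi (3 equiv), DME, −20 → 0 °C; MeI, DMPU, −40 °C → rt
Reagents that add atoms: iodomethane, CI
Why: Hoppe deblocking followed by enolate alkylation, in which MeLi attacks the carbamoyl group and releases the tetrasubstituted lithium enolate regiospecifically at C1–C2, whose C-methylation (as in conjugate addition–methylation routes to α-cuparenone) creates the gem-dimethyl carbon and unveils the C2 ketone without touching a stereocentre.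

Step 7
Reactants: 12 (3R)-3-[(1R)-1-hydroxy-4-methylcyclohex-3-en-1-yl]-2,2,3-trimethylcyclopentan-1-one
Product: 13 (4R)-4-[(1R)-1-hydroxy-4-methylcyclohex-3-en-1-yl]-4,5,5-trimethylcyclopent-2-en-1-one
Conditions: IBX, DMSO/PhF, 70 °C
Reagents that add atoms: none
Why: IBX (Nicolaou) dehydrogenation of a ketone that has only one enolisable α-position (C3), so a single enone with its β-carbon at C4 results.

Step 8
Reactants: 13 (4R)-4-[(1R)-1-hydroxy-4-methylcyclohex-3-en-1-yl]-4,5,5-trimethylcyclopent-2-en-1-one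
Product: 15 (3S,4R)-4-hydroxy-3-[(1R)-1-hydroxy-4-methylcyclohex-3-en-1-yl]-2,2,3-trimethylcyclopentan-1-one, via cyclic phenylboronate 14 (not isolated)
Conditions: PhB(OH)2, quinuclidine (20 mol %), 4 Å MS, CH2Cl2, 35 °C; 30% H2O2, pH 7 buffer, THF, 0 °C
Reagents that add atoms: phenylboronic acid, OB(O)c1ccccc1
Why: Falck boronic acid oxa-Michael addition in which the tertiary δ-hydroxyl forms a boronate hemiester whose amine-activated B–O adds to the enone β-carbon intramolecularly, necessarily on the face of the carbinol (cis-fused dioxaborinane), which sets C4 (R, oxygen cis to the cyclohexenyl carbinol) before buffered peroxide removes boron.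

Step 9
Reactants: 15 (3S,4R)-4-hydroxy-3-[(1R)-1-hydroxy-4-methylcyclohex-3-en-1-yl]-2,2,3-trimethylcyclopentan-1-one
Product: 16 (1R,3R,4S)-4-[(1R)-1-hydroxy-4-methylcyclohex-3-en-1-yl]-4,5,5-trimethylcyclopentane-1,3-diol
Conditions: Me4NBH(OAc)3, MeCN/AcOH, −30 °C
Reagents that add atoms: none
Why: Evans–Saksena hydroxyl-directed reduction in which acetoxy exchange binds boron to the C4 (and C1') oxygen and hydride is delivered intramolecularly to that face of the C2 carbonyl, giving the 1,3-trans diol (C2 R, hydroxyl on the face opposite to C4–OH).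

Step 10
Reactants: 16 (1R,3R,4S)-4-[(1R)-1-hydroxy-4-methylcyclohex-3-en-1-yl]-4,5,5-trimethylcyclopentane-1,3-diol
Product: 19 (1R,2S,4S)-4-bromo-2-[(1R)-1-hydroxy-4-methylcyclohex-3-en-1-yl]-2,3,3-trimethylcyclopentan-1-ol, via triol phenylboronate 17 (not isolated), via bromo phenylboronate 18 (not isolated)
Conditions: PhB(OH)2, 4 Å MS, CH2Cl2, rt; PPh3, CBr4, 0 °C → rt; 30% H2O2, pH 7 buffer, 0 °C
Reagents that add atoms: carbon tetrabromide, BrC(Br)(Br)Br
Why: Appel reaction in which, after the cis-related C4 and C1' hydroxyls are masked in situ as the six-membered phenylboronate (the trans C2 hydroxyl cannot join), the only free alcohol is converted through its alkoxyphosphonium ion into the bromide by SN2 inversion, placing bromine cis to C4–OH and the carbinol (C2 S).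

Step 11
Reactants: 19 (1R,2S,4S)-4-bromo-2-[(1R)-1-hydroxy-4-methylcyclohex-3-en-1-yl]-2,3,3-trimethylcyclopentan-1-ol
Product: 21 (1R,2S,4S)-4-bromo-2-[(1R,3S,4S)-3-bromo-4-chloro-1-hydroxy-4-methylcyclohexyl]-2,3,3-trimethylcyclopentan-1-ol, via titanium diolate 20 (not isolated)
Conditions: ClTi(OiPr)3 (1.1 equiv), CH2Cl2, rt; NBS, −20 °C
Reagents that add atoms: N-bromosuccinimide, O=C1CCC(=O)N1Br; chlorotitanium triisopropoxide, CC(C)O[Ti](Cl)(OC(C)C)OC(C)C
Why: Proposed new method: the 1,3-diol binds titanium so that a Ti–Cl unit is held on the face of the axial C1' oxygen, NBS forms bromonium ions reversibly on both faces, and only the one anti to that oxygen (the face not blocked 1,3-diaxially) can be opened by intramolecular chloride transfer to the tertiary carbon C4' across the boat-like ring, giving anti addition with Br equatorial and cis to the cyclopentyl group and Cl cis to C1'–OH (C4' S, C5' S) instead of the diaxial isomer expected from free chloride, the closest known reaction type being the titanium alkoxide-mediated bromochlorination of allylic alcohols with NBS and ClTi(OiPr)3 (Burns bromochlorination).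

**Compound list**
1 | 2,3-dimethylcyclopent-2-en-1-one | CC1=C(C)C(=O)CC1 | starting material
2 | (S)-2,3-dimethylcyclopent-2-en-1-ol | CC1=C(C)CC[C@@H]1O | intermediate
3 | (S)-2,3-dimethylcyclopent-2-en-1-yl N,N-diisopropylcarbamate | CC1=C(C)CC[C@@H]1OC(=O)N(C(C)C)C(C)C | intermediate
4 | cyclohexane-1,4-dione | O=C1CCC(=O)CC1 | starting material
5 | α-lithio carbamate (lithium in place of the carbinol hydrogen, retention) | CC1=C(C)CC[C@]1([Li])OC(=O)N(C(C)C)C(C)C | intermediate
6 | triisopropoxytitanium reagent (titanium on the carbamate carbon, inverted) | CC1=C(C)CC[C@@]1([Ti](OC(C)C)(OC(C)C)OC(C)C)OC(=O)N(C(C)C)C(C)C | intermediate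
7 | (3R)-3-(1-hydroxy-4-oxocyclohexyl)-2,3-dimethylcyclopent-1-en-1-yl N,N-diisopropylcarbamate | CC1=C(OC(=O)N(C(C)C)C(C)C)CC[C@@]1(C)C1(O)CCC(=O)CC1 | intermediate
8 | dilithio enolate of 7 (lithium alkoxide at C1', lithium enolate C4'=C5') | CC1=C(OC(=O)N(C(C)C)C(C)C)CC[C@@]1(C)[C@@]1(O[Li])CCC(O[Li])=CC1 | intermediate
9 | (4R)-4-[(1R)-3-(diisopropylcarbamoyloxy)-1,2-dimethylcyclopent-2-en-1-yl]-4-hydroxycyclohex-1-en-1-yl trifluoromethanesulfonate | CC1=C(OC(=O)N(C(C)C)C(C)C)CC[C@@]1(C)[C@@]1(O)CCC(OS(=O)(=O)C(F)(F)F)=CC1 | intermediate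
10 | (3R)-3-[(1R)-1-hydroxy-4-methylcyclohex-3-en-1-yl]-2,3-dimethylcyclopent-1-en-1-yl N,N-diisopropylcarbamate | CC1=C(OC(=O)N(C(C)C)C(C)C)CC[C@@]1(C)[C@@]1(O)CCC(C)=CC1 | intermediate
11 | lithium enolate released from 10 (lithium alkoxide at C1', enolate C1=C2) | CC1=C(O[Li])CC[C@@]1(C)[C@@]1(O[Li])CCC(C)=CC1 | intermediate
12 | (3R)-3-[(1R)-1-hydroxy-4-methylcyclohex-3-en-1-yl]-2,2,3-trimethylcyclopentan-1-one | CC1(C)C(=O)CC[C@@]1(C)[C@@]1(O)CCC(C)=CC1 | intermediate
13 | (4R)-4-[(1R)-1-hydroxy-4-methylcyclohex-3-en-1-yl]-4,5,5-trimethylcyclopent-2-en-1-one | CC1(C)C(=O)C=C[C@@]1(C)[C@@]1(O)CCC(C)=CC1 | intermediate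
14 | cyclic phenylboronate bridging the C4 and C1' oxygens of 15 (cis-fused dioxaborinane, C2 ketone) | CC1(C)C(=O)C[C@@H](OB(c2ccccc2)O3)[C@@]1(C)[C@]31CCC(C)=CC1 | intermediate
15 | (3S,4R)-4-hydroxy-3-[(1R)-1-hydroxy-4-methylcyclohex-3-en-1-yl]-2,2,3-trimethylcyclopentan-1-one | CC1(C)C(=O)C[C@@H](O)[C@@]1(C)[C@@]1(O)CCC(C)=CC1 | intermediate
16 | (1R,3R,4S)-4-[(1R)-1-hydroxy-4-methylcyclohex-3-en-1-yl]-4,5,5-trimethylcyclopentane-1,3-diol (C2–OH trans to C4–OH) | CC1(C)[C@H](O)C[C@@H](O)[C@@]1(C)[C@@]1(O)CCC(C)=CC1 | intermediate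
17 | phenylboronate of 16 across the C4 and C1' oxygens, C2–OH free | CC1(C)[C@H](O)C[C@@H](OB(c2ccccc2)O3)[C@@]1(C)[C@]31CCC(C)=CC1 | intermediate
18 | phenylboronate of 19 across the C4 and C1' oxygens | CC1(C)[C@@H](Br)C[C@@H](OB(c2ccccc2)O3)[C@@]1(C)[C@]31CCC(C)=CC1 | intermediate
19 | (1R,2S,4S)-4-bromo-2-[(1R)-1-hydroxy-4-methylcyclohex-3-en-1-yl]-2,3,3-trimethylcyclopentan-1-ol | CC1(C)[C@@H](Br)C[C@@H](O)[C@@]1(C)[C@@]1(O)CCC(C)=CC1 | intermediate
20 | chloro(isopropoxy)titanium diolate of 19 (titanium bridging the C4 and C1' oxygens) | CC1(C)[C@@H](Br)C[C@@H](O[Ti](Cl)(OC(C)C)O2)[C@@]1(C)[C@]21CCC(C)=CC1 | intermediate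
21 | (1R,2S,4S)-4-bromo-2-[(1R,3S,4S)-3-bromo-4-chloro-1-hydroxy-4-methylcyclohexyl]-2,3,3-trimethylcyclopentan-1-ol | CC1(C)[C@@H](Br)C[C@@H](O)[C@@]1(C)[C@@]1(O)CC[C@](C)(Cl)[C@@H](Br)C1 | target

**Step count and risks**
Total step count: 11. Longest linear sequence: 11 steps (1 to 21; 4 is bought).

Three steps most likely to fail:

Step 3. The homoaldol has to form a quaternary carbon next to a tertiary alkoxide from a fully substituted allyl unit; slow addition or α-attack are the dangers. The fallback sets out from 1 and comes back at 7. Compound 1 is reduced with (S)-2-methyl-CBS-oxazaborolidine and BH3·SMe2 to (R)-2,3-dimethylcyclopent-2-en-1-ol F1, which is carbamoylated (NaH, iPr2NCOCl) to (R)-2,3-dimethylcyclopent-2-en-1-yl N,N-diisopropylcarbamate F2. Lithiation as in step 3 and a Me3SnCl quench, which enters at the γ-carbon anti to lithium, give the storable (3S)-2,3-dimethyl-3-(trimethylstannyl)cyclopent-1-en-1-yl N,N-diisopropylcarbamate F3. TiCl4 at −78 °C in CH2Cl2 then exchanges tin for titanium in an anti-SE' sense, which puts the metal back on the oxygen-bearing carbon on the face needed, and this far more Lewis acidic trichlorotitanium homoenolate adds to 4 through the same closed transition state to give 7.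

Step 10. SN2 displacement at a secondary carbon flanked by CMe2, on the face shared with the carbinol, can lose to elimination or methyl shift. The fallback sets out from 13 and comes back at 19 (it also bypasses steps 8 and 9) by moving the carbonyl to C4 and letting bromide add reversibly. Weitz–Scheffer epoxidation (30% H2O2, NaOH, MeOH, 0 °C) gives the epoxy ketone with the oxirane anti to the carbinol, 4-[(1R)-1-hydroxy-4-methylcyclohex-3-en-1-yl]-3,3,4-trimethyl-6-oxabicyclo[3.1.0]hexan-2-one F4. Wharton transposition (N2H4·H2O, AcOH, MeOH) gives the allylic alcohol 5-[(1R)-1-hydroxy-4-methylcyclohex-3-en-1-yl]-4,4,5-trimethylcyclopent-2-en-1-ol F5, whose carbinol configuration is irrelevant. MnO2 in CH2Cl2 oxidises it to (5R)-5-[(1R)-1-hydroxy-4-methylcyclohex-3-en-1-yl]-4,4,5-trimethylcyclopent-2-en-1-one F6. Reversible conjugate addition of bromide (TMSBr, CH2Cl2, −40 °C, aqueous work-up) is expected to settle on the cis-1,3 isomer with bromine and the large carbinol both pseudo-equatorial, (2R,4S)-4-bromo-2-[(1R)-1-hydroxy-4-methylcyclohex-3-en-1-yl]-2,3,3-trimethylcyclopentan-1-one F7. Reduction with NaBH4 and CeCl3·7H2O in MeOH at −78 °C, hydride entering from the methyl face of C5, gives 19.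

Step 11. Free chloride would favour the diaxial isomer (Br trans to the cyclopentyl group), and the C1' oxygen itself can capture the bromonium ion. The fallback sets out from 19 and comes back at 21 and uses that capture deliberately. NBS alone in CH2Cl2 at 0 °C gives the bromo ether in which the C1' oxygen bridges to C4' and the ring bromine is anti to the oxygen bridge, (1R,2S,4S)-4-bromo-2-(2-bromo-1-methyl-7-oxabicyclo[2.2.1]heptan-4-yl)-2,3,3-trimethylcyclopentan-1-ol F8. TiCl4 in CH2Cl2 at −78 °C then ionises the strained tertiary C4'–O bond with assistance from the anti bromine and returns chloride to C4' on the face the oxygen leaves, which gives 21 after aqueous work-up.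

**Further compounds**
F1 | step 3 | (R)-2,3-dimethylcyclopent-2-en-1-ol | CC1=C(C)CC[C@H]1O
F2 | step 3 | (R)-2,3-dimethylcyclopent-2-en-1-yl N,N-diisopropylcarbamate | CC1=C(C)CC[C@H]1OC(=O)N(C(C)C)C(C)C
F3 | step 3 | (3S)-2,3-dimethyl-3-(trimethylstannyl)cyclopent-1-en-1-yl N,N-diisopropylcarbamate | CC1=C(OC(=O)N(C(C)C)C(C)C)CC[C@]1(C)[Sn](C)(C)C
F4 | step 10 | 4-[(1R)-1-hydroxy-4-methylcyclohex-3-en-1-yl]-3,3,4-trimethyl-6-oxabicyclo[3.1.0]hexan-2-one (oxirane anti to the carbinol) | CC1(C)C(=O)[C@@H]2O[C@@H]2[C@@]1(C)[C@@]1(O)CCC(C)=CC1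
F5 | step 10 | 5-[(1R)-1-hydroxy-4-methylcyclohex-3-en-1-yl]-4,4,5-trimethylcyclopent-2-en-1-ol (ring hydroxyl trans to the carbinol) | CC1(C)C=C[C@H](O)[C@@]1(C)[C@@]1(O)CCC(C)=CC1
F6 | step 10 | (5R)-5-[(1R)-1-hydroxy-4-methylcyclohex-3-en-1-yl]-4,4,5-trimethylcyclopent-2-en-1-one | CC1(C)C=CC(=O)[C@@]1(C)[C@@]1(O)CCC(C)=CC1
F7 | step 10 | (2R,4S)-4-bromo-2-[(1R)-1-hydroxy-4-methylcyclohex-3-en-1-yl]-2,3,3-trimethylcyclopentan-1-one | CC1(C)[C@@H](Br)CC(=O)[C@@]1(C)[C@@]1(O)CCC(C)=CC1
F8 | step 11 | (1R,2S,4S)-4-bromo-2-(2-bromo-1-methyl-7-oxabicyclo[2.2.1]heptan-4-yl)-2,3,3-trimethylcyclopentan-1-ol (ring bromine anti to the oxygen bridge) | CC1(C)[C@@H](Br)C[C@@H](O)[C@@]1(C)[C@]12CC[C@](C)(O1)[C@@H](Br)C2
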